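**Plan**

- Numbering used throughout: carbocycle C1 (CHOAc), C2, C3, C4 (CHMe), C5, C6 (C=O), C7, C8 (C(OH)Me), C9=C10, C11 (O, iPr), C12, C13, C14 (O, Me), with C14 bonded to C1; the ether oxygen bridges C11 and C14.
- Cuts, last-formed bond first: C2–C3 (ring-closing metathesis, then saturation), C6–C7 (dithiane anion on an epoxide), C9=C10 (Julia–Kocienski), then the two C–O bonds of the THF together with the C1 and C10 hydroxyls.
- Enabling feature: the cis-2,5-THF ring (O, C11, C12, C13, C14) has both α-carbons fully substituted, an oxygen on C1 next to C14, and a carbon (C10) on C11 that can start as CH2OH. This is the syn-dioxygenation pattern of the 1,5-diene C1=C14(Me)–C13–C12–C11(iPr)=C10, so a single permanganate oxidation of a (Z)-dienoyl sultam delivers it.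
- Forward order: six steps to the (Z)-dienoyl imide; oxidative cyclisation (the THF, the only ring before the macrocycle); C10 to a tetrazolyl sulfone and C2 to a vinyl group; olefination with the C7–C9 epoxy aldehyde; epoxide opening by the C3–C6 dithiane; then the 14-membered ring by metathesis at C2=C3 and diimide reduction.
- Stereochemistry: C1, C14 and C11 from the Mn step (two syn additions through one metal, (Z)-alkene, enoyl face chosen by the (2S)-sultam); C8 from (S)-2-methylglycidol; C4 from (S)-3-bromo-2-methylpropan-1-ol; (E)-C9=C10 from the Julia–Kocienski step.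

Key step: step 7

Assumption: the usual model for non-chelated additions to N-enoyl bornane-10,2-sultams (s-cis enoyl, C=O anti to SO2, Cα-re attack for the (2R)-sultam) is taken to hold for permanganate; the target needs Cα-si attack at C1, so the (2S)-sultam is used, and its antipode would replace it with no other change if the sense proved opposite.

**Route**

Step 1
Reactants: 1 3-methylbutan-2-one; 2 3-bromoprop-1-yne
Product: 4 2-methylhept-6-yn-3-one, via lithium enolate 3 (not isolated)
Conditions: LDA, THF, −78 °C; then 2, −78 → 0 °C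
Reagents that add atoms: none
Why: LDA deprotonates the methyl group under kinetic control and the less substituted lithium enolate is C-alkylated by the propargylic bromide (ketone enolate alkylation).

Step 2
Reactants: 4 2-methylhept-6-yn-3-one
Product: 5 6-methyl-5-methylidenehept-1-yne
Conditions: Ph3PCH3Br, KOtBu, THF, 0 °C → rt
Reagents that add atoms: methyltriphenylphosphonium bromide, C[P+](c1ccccc1)(c1ccccc1)c1ccccc1.[Br-]
Why: Wittig methylenation of the isopropyl ketone with the non-stabilised ylide installs the 1,1-disubstituted alkene C10=C11, the terminal alkyne being at most reversibly deprotonated by excess ylide.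

Step 3
Reactants: 5 6-methyl-5-methylidenehept-1-yne
Product: 7 methyl 7-methyl-6-methylideneoct-2-ynoate, via lithium acetylide 6 (not isolated)
Conditions: n-BuLi, THF, −78 °C; then ClCO2Me, −78 → 0 °C
Reagents that add atoms: methyl chloroformate, COC(=O)Cl
Why: deprotonation of the terminal alkyne and C-acylation of the lithium acetylide by the chloroformate is the standard preparation of 2-alkynoates.

Step 4
Reactants: 7 methyl 7-methyl-6-methylideneoct-2-ynoate
Product: 9 methyl (2Z)-3,7-dimethyl-6-methylideneoct-2-enoate, via alkenylcuprate 8 (not isolated)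
Conditions: Me2CuLi (from MeLi, CuI), THF, −78 °C; then MeOH, −78 °C
Reagents that add atoms: lithium dimethylcuprate, [Li+].C[Cu-]C
Why: syn-carbocupration of the alkynoate places the new methyl on C14 cis to copper, and protonation at −78 °C with retention leaves the chain and the ester cis, i.e. the (Z)-C1=C14 enoate (conjugate addition of a Gilman cuprate to a 2-ynoate).

Step 5
Reactants: 9 methyl (2Z)-3,7-dimethyl-6-methylideneoct-2-enoate
Product: 10 (2Z)-3,7-dimethyl-6-methylideneoct-2-enoic acid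
Conditions: LiOH, THF/MeOH/H2O, rt; then 1 M HCl
Reagents that add atoms: lithium hydroxide, [Li+].[OH-]
Why: ester saponification by acyl substitution at room temperature offers the trisubstituted (Z)-alkene no pathway for isomerisation.

Step 6
Reactants: 10 (2Z)-3,7-dimethyl-6-methylideneoct-2-enoic acid; 11 (2S)-bornane-10,2-sultam
Product: 14 N-[(2Z)-3,7-dimethyl-6-methylideneoct-2-enoyl]-(2S)-bornane-10,2-sultam, via acid chloride 12 (not isolated), via sodium sultamide 13 (not isolated)
Conditions: (COCl)2, DMF (cat.), CH2Cl2, 0 °C; then 11, NaH, toluene, 0 °C → rt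
Reagents that add atoms: none
Why: N-acylation of the sodium salt of the sultam by the acid chloride is the standard entry to N-enoyl sultams and, with no amine base present, avoids ketene formation and loss of the (Z)-geometry.

Step 7
Reactants: 14 N-[(2Z)-3,7-dimethyl-6-methylideneoct-2-enoyl]-(2S)-bornane-10,2-sultam
Product: 16 N-{(2S)-2-hydroxy-2-[(2S,5S)-5-(hydroxymethyl)-2-methyl-5-(propan-2-yl)oxolan-2-yl]acetyl}-(2S)-bornane-10,2-sultam, via manganate(V) diester 15 (not isolated)
Conditions: KMnO4 (1.4 equiv), AcOH (3 equiv), acetone/H2O (pH ≈ 6), −35 → −10 °C; then aq Na2S2O5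
Reagents that add atoms: potassium permanganate, [K+].[O-][Mn](=O)(=O)=O
Why: Permanganate adds (3+2) to the conjugated C1=C14 alkene to give the cyclic manganate(V) diester 15, which after oxidation to Mn(VI) by a second permanganate adds (3+2) across C10=C11 from the same metal centre, and hydrolysis of the Mn(IV) diester releases the diol. The closest known reaction is the permanganate oxidative cyclisation of 1,5-dienoyl camphorsultams to cis-2,5-disubstituted THF diols. The THF ring (O, C11, C12, C13, C14) closes in a 5-exo sense by intramolecular syn-oxometallation of the 1,1-disubstituted alkene, the oxygen on C14 being already bound to manganese. C1 is set by the enoyl face that the (2S)-sultam leaves open (Cα-si in the s-cis, C=O/SO2-anti imide), C14 by syn addition to the (Z)-alkene, and C11 by delivery of both ring C–O bonds from one manganese, which can only give the cis-THF. The step needs attack at the enoyl alkene before the isolated one and on a single face: the first is secured by the preference of permanganate for electron-poor conjugated alkenes, the second by the auxiliary, and acetic acid buffering at low temperature keeps the manganate esters from over-oxidising to ketols.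

Step 8
Reactants: 16 THF diol imide
Product: 17 N-{(2S)-2-hydroxy-2-[(2S,5S)-2-methyl-5-{[(1-phenyl-1H-tetrazol-5-yl)sulfanyl]methyl}-5-(propan-2-yl)oxolan-2-yl]acetyl}-(2S)-bornane-10,2-sultam
Conditions: 1-phenyl-1H-tetrazole-5-thiol, PPh3, DIAD, THF, 0 → 40 °C
Reagents that add atoms: 1-phenyl-1H-tetrazole-5-thiol, Sc1nnnn1-c1ccccc1
Why: Mitsunobu thioetherification activates only the primary C10 hydroxyl (the secondary C1 hydroxyl lies between a quaternary carbon and the imide and is not displaced), and the acidic, strongly nucleophilic thiol is the kind of partner that still substitutes a neopentyl-type oxyphosphonium salt.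

Step 9
Reactants: 17 C10 tetrazolyl sulfide
Product: 18 C1 tert-butyldimethylsilyl ether of 17
Conditions: TBSOTf, 2,6-lutidine, CH2Cl2, 0 °C
Reagents that add atoms: tert-butyldimethylsilyl trifluoromethanesulfonate, CC(C)(C)[Si](C)(C)OS(=O)(=O)C(F)(F)F
Why: the silyl triflate silylates the hindered secondary α-hydroxy imide without enolising it, and the ether masks C1–OH through the hydride, ylide and carbanion steps that follow.

Step 10
Reactants: 18 silylated imide
Product: 19 (2R)-2-[(tert-butyldimethylsilyl)oxy]-2-[(2S,5S)-2-methyl-5-{[(1-phenyl-1H-tetrazol-5-yl)sulfanyl]methyl}-5-(propan-2-yl)oxolan-2-yl]ethan-1-ol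
Conditions: LiBH4, THF, MeOH (1 equiv), 0 °C → rt
Reagents that add atoms: none
Why: reductive cleavage of the N-acyl sultam by borohydride gives the C2 primary alcohol and returns the auxiliary, the transient aldehyde being reduced faster than it can enolise, so C1 is untouched (S to R is a priority change only).

Step 11
Reactants: 19 C2 alcohol
Product: 20 (2S)-2-[(tert-butyldimethylsilyl)oxy]-2-[(2S,5S)-2-methyl-5-{[(1-phenyl-1H-tetrazol-5-yl)sulfanyl]methyl}-5-(propan-2-yl)oxolan-2-yl]acetaldehyde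
Conditions: DMP, NaHCO3, CH2Cl2, rt
Reagents that add atoms: none
Why: Dess–Martin oxidation stops at the α-silyloxy aldehyde under buffered, non-basic conditions that neither epimerise C1 nor oxidise the electron-poor heteroaryl sulfide.

Step 12
Reactants: 20 C2 aldehyde
Product: 21 5-({(2S,5S)-5-[(1R)-1-[(tert-butyldimethylsilyl)oxy]prop-2-en-1-yl]-5-methyl-2-(propan-2-yl)oxolan-2-yl}methylsulfanyl)-1-phenyl-1H-tetrazole
Conditions: Ph3PCH3Br, KOtBu, THF, 0 °C
Reagents that add atoms: methyltriphenylphosphonium bromide, C[P+](c1ccccc1)(c1ccccc1)c1ccccc1.[Br-]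
Why: Wittig methylenation of the α-silyloxy aldehyde gives the C1 vinyl group (its terminal carbon is the one later lost as ethene), the hindered α-position being slow to enolise.

Step 13
Reactants: 21 vinyl sulfide
Product: 22 5-({(2S,5S)-5-[(1R)-1-[(tert-butyldimethylsilyl)oxy]prop-2-en-1-yl]-5-methyl-2-(propan-2-yl)oxolan-2-yl}methanesulfonyl)-1-phenyl-1H-tetrazole
Conditions: (NH4)6Mo7O24·4H2O (cat.), 30% H2O2, EtOH, 0 °C → rt
Reagents that add atoms: hydrogen peroxide, OO
Why: molybdate-catalysed peroxide oxidation takes the tetrazolyl sulfide to the sulfone and leaves the monosubstituted alkene and the silyl ether alone (standard preparation of Julia–Kocienski sulfones).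

Step 14
Reactants: 23 (S)-2-methylglycidol
Product: 24 (2R)-2-methyloxirane-2-carbaldehyde
Conditions: (COCl)2, DMSO, CH2Cl2, −78 °C; then Et3N, −78 → −20 °C; used as a dried solution
Reagents that add atoms: none
Why: Swern oxidation of the epoxy alcohol gives the volatile epoxy aldehyde, whose quaternary α-carbon (the future C8) cannot epimerise (S to R is a priority change only).

Step 15
Reactants: 22 C10 sulfone; 24 (2R)-2-methyloxirane-2-carbaldehyde
Product: 26 tert-butyldimethyl{[(1R)-1-[(2S,5S)-2-methyl-5-{(E)-2-[(2S)-2-methyloxiran-2-yl]ethenyl}-5-(propan-2-yl)oxolan-2-yl]prop-2-en-1-yl]oxy}silane, via sulfonyl carbanion 25 (not isolated)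
Conditions: KHMDS, DME, −70 °C, 20 min; then 24, −70 → −20 °C
Reagents that add atoms: none
Why: Julia–Kocienski olefination, in which the potassium sulfonyl carbanion adds to the non-enolisable aldehyde and Smiles rearrangement with loss of SO2 and the tetrazololate gives the alkene, the potassium/DME conditions and the two bulky neighbours favouring (E)-C9=C10, while the ring oxygen β to the carbanion is a poor leaving group at −70 °C.

Step 16
Reactants: 27 (2S)-3-bromo-2-methylpropan-1-ol
Product: 28 [(2S)-3-bromo-2-methylpropoxy](tert-butyl)dimethylsilane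
Conditions: TBSCl, imidazole, CH2Cl2, rt
Reagents that add atoms: tert-butyldimethylsilyl chloride, CC(C)(C)[Si](C)(C)Cl
Why: silylation of the primary alcohol protects it from the basic dithiane anion of the next step.

Step 17
Reactants: 28 silyl ether bromide; 29 1,3-dithiane
Product: 31 tert-butyl{[(2R)-3-(1,3-dithian-2-yl)-2-methylpropyl]oxy}dimethylsilane, via 2-lithio-1,3-dithiane 30 (not isolated)
Conditions: n-BuLi, THF, −30 °C; then 28, DMPU, −78 °C → rt
Reagents that add atoms: none
Why: alkylation of 2-lithio-1,3-dithiane by the primary bromide (Corey–Seebach reaction) forms the C5–C6 bond with C6 masked as an acyl-anion equivalent, the stereocentre C4 not being involved.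

Step 18
Reactants: 31 silylated dithiane
Product: 32 (2R)-3-(1,3-dithian-2-yl)-2-methylpropan-1-ol
Conditions: TBAF, THF, rt
Reagents that add atoms: none
Why: fluoride cleaves the primary silyl ether and leaves the thioacetal untouched.

Step 19
Reactants: 32 dithiane alcohol
Product: 33 (2R)-3-(1,3-dithian-2-yl)-2-methylpropanal
Conditions: (COCl)2, DMSO, CH2Cl2, −78 °C; then iPr2NEt, −78 → −30 °C; used crude
Reagents that add atoms: none
Why: Swern oxidation with the hindered amine base gives the α-methyl aldehyde at low temperature with minimal enolisation at C4 and does not oxidise the dithiane sulfur.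

Step 20
Reactants: 33 dithiane aldehyde
Product: 34 2-[(2R)-2-methylbut-3-en-1-yl]-1,3-dithiane
Conditions: Ph3PCH3Br, KOtBu, THF, −78 → 0 °C
Reagents that add atoms: methyltriphenylphosphonium bromide, C[P+](c1ccccc1)(c1ccccc1)c1ccccc1.[Br-]
Why: Wittig methylenation of the freshly made aldehyde gives the C3 vinyl group (its terminal carbon is lost later as ethene) faster than the ylide epimerises C4.

Step 21
Reactants: 34 vinyl dithiane; 26 vinyl epoxide
Product: 36 (2R,3E)-4-[(2S,5S)-5-[(1R)-1-[(tert-butyldimethylsilyl)oxy]prop-2-en-1-yl]-5-methyl-2-(propan-2-yl)oxolan-2-yl]-2-methyl-1-{2-[(2R)-2-methylbut-3-en-1-yl]-1,3-dithian-2-yl}but-3-en-2-ol, via lithiated dithiane 35 (not isolated)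
Conditions: t-BuLi, THF/HMPA (10:1), −78 °C; then 26, −78 → −30 °C
Reagents that add atoms: none
Why: the 2-lithio-2-alkyl-1,3-dithiane opens the 2,2-disubstituted epoxide by SN2 attack at its CH2 (C7), because the allylic epoxide carbon C8 is quaternary and the SN2′ terminus C10 sits next to the quaternary C11, so the C6–C7 bond forms and C8–O keeps its configuration (dithiane–epoxide coupling).

Step 22
Reactants: 36 silylated seco-diene
Product: 37 (1R)-1-[(2S,5S)-5-[(1E,3R)-3-hydroxy-3-methyl-4-{2-[(2R)-2-methylbut-3-en-1-yl]-1,3-dithian-2-yl}but-1-en-1-yl]-2-methyl-5-(propan-2-yl)oxolan-2-yl]prop-2-en-1-ol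
Conditions: TBAF, THF, rt → 45 °C
Reagents that add atoms: none
Why: fluoride removes the hindered secondary silyl ether while the dithiane still masks the ketone, so no β-hydroxy ketone is exposed to the basic reagent.

Step 23
Reactants: 37 diol
Product: 38 C1 acetate of 37
Conditions: Ac2O, pyridine, DMAP (cat.), CH2Cl2, 0 °C → rt
Reagents that add atoms: acetic anhydride, CC(=O)OC(C)=O
Why: DMAP-catalysed acetylation esterifies the secondary C1 hydroxyl and leaves the tertiary C8 hydroxyl, which needs far more forcing conditions.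

Step 24
Reactants: 38 acetate dithiane
Product: 39 (1R)-1-[(2S,5S)-5-[(1E,3R,7R)-3-hydroxy-3,7-dimethyl-5-oxonona-1,8-dien-1-yl]-2-methyl-5-(propan-2-yl)oxolan-2-yl]prop-2-en-1-yl acetate
Conditions: MeI, CaCO3, MeCN/H2O (9:1), 45 °C
Reagents that add atoms: water, O
Why: S-methylation and hydrolysis of the 1,3-dithiane under carbonate buffering release the C6 ketone under neutral conditions that spare the tertiary allylic alcohol, the acetate and the new β-hydroxy ketone (alkylative dethioacetalisation).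

Step 25
Reactants: 39 keto diene
Product: 40 macrocyclic 2,9-diene (2-ene analogue of the target; C2=C3 expected mainly E)
Conditions: second-generation Ru–NHC benzylidene metathesis catalyst (10 mol%), CH2Cl2 (1 mM), 40 °C
Reagents that add atoms: none
Why: ring-closing metathesis of the two monosubstituted alkenes closes the 14-membered carbocycle at C2=C3 with loss of ethene, the C9=C10 alkene between two fully substituted carbons being inert to the catalyst, and either C2=C3 geometry serves.

Step 26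
Reactants: 40 macrocyclic diene
Product: 41 target (1R,4S,8R,9E,11S,14S)
Conditions: KO2CN=NCO2K, AcOH, MeOH, 0 °C → rt
Reagents that add atoms: none
Why: diimide reduction transfers H2 in a concerted syn manner at a rate that falls steeply with steric hindrance, so C2=C3 is saturated while C9=C10, flanked by the fully substituted C8 and C11, and the allylic acetate (no hydrogenolysis with diimide) remain.

**Compound list**

1 | 3-methylbutan-2-one | CC(C)C(C)=O | starting material
2 | 3-bromoprop-1-yne (propargyl bromide) | BrCC#C | starting material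
3 | lithium 3-methylbut-1-en-2-olate | [Li+].[O-]C(=C)C(C)C | intermediate (not isolated)
4 | 2-methylhept-6-yn-3-one | CC(C)C(=O)CCC#C | intermediate
5 | 6-methyl-5-methylidenehept-1-yne | CC(C)C(=C)CCC#C | intermediate
6 | lithium 6-methyl-5-methylidenehept-1-yn-1-ide | [Li+].[C-]#CCCC(=C)C(C)C | intermediate (not isolated)
7 | methyl 7-methyl-6-methylideneoct-2-ynoate | COC(=O)C#CCCC(=C)C(C)C | intermediate
8 | lithium alkenyl(methyl)cuprate from syn-carbocupration of 7 (Cu on C1, cis to the new methyl) | [Li+].COC(=O)/C([Cu-]C)=C(C)\CCC(=C)C(C)C | intermediate (not isolated)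
9 | methyl (2Z)-3,7-dimethyl-6-methylideneoct-2-enoate | COC(=O)/C=C(C)\CCC(=C)C(C)C | intermediate
10 | (2Z)-3,7-dimethyl-6-methylideneoct-2-enoic acid | OC(=O)/C=C(C)\CCC(=C)C(C)C | intermediate
11 | (2S)-bornane-10,2-sultam [(1R,2S,4S); (+)-2,10-camphorsultam] | CC1(C)[C@H]2CC[C@@]13CS(=O)(=O)N[C@H]3C2 | starting material
12 | (2Z)-3,7-dimethyl-6-methylideneoct-2-enoyl chloride | ClC(=O)/C=C(C)\CCC(=C)C(C)C | intermediate (not isolated)
13 | sodium salt of 11 | [Na+].CC1(C)[C@H]2CC[C@@]13CS(=O)(=O)[N-][C@H]3C2 | intermediate (not isolated)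
14 | N-[(2Z)-3,7-dimethyl-6-methylideneoct-2-enoyl]-(2S)-bornane-10,2-sultam | CC1(C)[C@H]2CC[C@@]13CS(=O)(=O)N([C@H]3C2)C(=O)/C=C(C)\CCC(=C)C(C)C | intermediate (key-step precursor)
15 | potassium cyclic manganate(V) diester across C1 and C14 of 14 | [K+].CC1(C)[C@H]2CC[C@@]13CS(=O)(=O)N([C@H]3C2)C(=O)[C@H]4O[Mn-](=O)(=O)O[C@@]4(C)CCC(=C)C(C)C | intermediate (not isolated)
16 | N-{(2S)-2-hydroxy-2-[(2S,5S)-5-(hydroxymethyl)-2-methyl-5-(propan-2-yl)oxolan-2-yl]acetyl}-(2S)-bornane-10,2-sultam | CC1(C)[C@H]2CC[C@@]13CS(=O)(=O)N([C@H]3C2)C(=O)[C@@H](O)[C@]4(C)CC[C@@](CO)(C(C)C)O4 | intermediate (key-step product)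
17 | N-{(2S)-2-hydroxy-2-[(2S,5S)-2-methyl-5-{[(1-phenyl-1H-tetrazol-5-yl)sulfanyl]methyl}-5-(propan-2-yl)oxolan-2-yl]acetyl}-(2S)-bornane-10,2-sultam | CC1(C)[C@H]2CC[C@@]13CS(=O)(=O)N([C@H]3C2)C(=O)[C@@H](O)[C@]4(C)CC[C@@](CSc5nnnn5-c5ccccc5)(C(C)C)O4 | intermediate
18 | C1 tert-butyldimethylsilyl ether of 17 (C1 S) | CC1(C)[C@H]2CC[C@@]13CS(=O)(=O)N([C@H]3C2)C(=O)[C@@H](O[Si](C)(C)C(C)(C)C)[C@]4(C)CC[C@@](CSc5nnnn5-c5ccccc5)(C(C)C)O4 | intermediate
19 | (2R)-2-[(tert-butyldimethylsilyl)oxy]-2-[(2S,5S)-2-methyl-5-{[(1-phenyl-1H-tetrazol-5-yl)sulfanyl]methyl}-5-(propan-2-yl)oxolan-2-yl]ethan-1-ol | OC[C@@H](O[Si](C)(C)C(C)(C)C)[C@]1(C)CC[C@@](CSc2nnnn2-c2ccccc2)(C(C)C)O1 | intermediate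
20 | (2S)-2-[(tert-butyldimethylsilyl)oxy]-2-[(2S,5S)-2-methyl-5-{[(1-phenyl-1H-tetrazol-5-yl)sulfanyl]methyl}-5-(propan-2-yl)oxolan-2-yl]acetaldehyde | O=C[C@@H](O[Si](C)(C)C(C)(C)C)[C@]1(C)CC[C@@](CSc2nnnn2-c2ccccc2)(C(C)C)O1 | intermediate
21 | 5-({(2S,5S)-5-[(1R)-1-[(tert-butyldimethylsilyl)oxy]prop-2-en-1-yl]-5-methyl-2-(propan-2-yl)oxolan-2-yl}methylsulfanyl)-1-phenyl-1H-tetrazole | C=C[C@@H](O[Si](C)(C)C(C)(C)C)[C@]1(C)CC[C@@](CSc2nnnn2-c2ccccc2)(C(C)C)O1 | intermediate
22 | 5-({(2S,5S)-5-[(1R)-1-[(tert-butyldimethylsilyl)oxy]prop-2-en-1-yl]-5-methyl-2-(propan-2-yl)oxolan-2-yl}methanesulfonyl)-1-phenyl-1H-tetrazole | C=C[C@@H](O[Si](C)(C)C(C)(C)C)[C@]1(C)CC[C@@](CS(=O)(=O)c2nnnn2-c2ccccc2)(C(C)C)O1 | intermediate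
23 | (S)-2-methylglycidol [(2S)-(2-methyloxiran-2-yl)methanol] | OC[C@@]1(C)CO1 | starting material
24 | (2R)-2-methyloxirane-2-carbaldehyde | O=C[C@@]1(C)CO1 | intermediate
25 | potassium α-sulfonyl carbanion of 22 (at C10) | [K+].C=C[C@@H](O[Si](C)(C)C(C)(C)C)[C@]1(C)CC[C@@]([CH-]S(=O)(=O)c2nnnn2-c2ccccc2)(C(C)C)O1 | intermediate (not isolated)
26 | tert-butyldimethyl{[(1R)-1-[(2S,5S)-2-methyl-5-{(E)-2-[(2S)-2-methyloxiran-2-yl]ethenyl}-5-(propan-2-yl)oxolan-2-yl]prop-2-en-1-yl]oxy}silane | C=C[C@@H](O[Si](C)(C)C(C)(C)C)[C@]1(C)CC[C@@](/C=C/[C@@]2(C)CO2)(C(C)C)O1 | intermediate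
27 | (2S)-3-bromo-2-methylpropan-1-ol | OC[C@H](C)CBr | starting material
28 | [(2S)-3-bromo-2-methylpropoxy](tert-butyl)dimethylsilane | CC(C)(C)[Si](C)(C)OC[C@H](C)CBr | intermediate
29 | 1,3-dithiane | C1CSCSC1 | starting material
30 | 2-lithio-1,3-dithiane | [Li]C1SCCCS1 | intermediate (not isolated)
31 | tert-butyl{[(2R)-3-(1,3-dithian-2-yl)-2-methylpropyl]oxy}dimethylsilane | CC(C)(C)[Si](C)(C)OC[C@H](C)CC1SCCCS1 | intermediate
32 | (2R)-3-(1,3-dithian-2-yl)-2-methylpropan-1-ol | OC[C@H](C)CC1SCCCS1 | intermediate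
33 | (2R)-3-(1,3-dithian-2-yl)-2-methylpropanal | O=C[C@H](C)CC1SCCCS1 | intermediate
34 | 2-[(2R)-2-methylbut-3-en-1-yl]-1,3-dithiane | C=C[C@H](C)CC1SCCCS1 | intermediate
35 | 2-lithio-2-[(2R)-2-methylbut-3-en-1-yl]-1,3-dithiane | [Li]C1(C[C@@H](C)C=C)SCCCS1 | intermediate (not isolated)
36 | (2R,3E)-4-[(2S,5S)-5-[(1R)-1-[(tert-butyldimethylsilyl)oxy]prop-2-en-1-yl]-5-methyl-2-(propan-2-yl)oxolan-2-yl]-2-methyl-1-{2-[(2R)-2-methylbut-3-en-1-yl]-1,3-dithian-2-yl}but-3-en-2-ol | C=C[C@@H](O[Si](C)(C)C(C)(C)C)[C@]1(C)CC[C@@](/C=C/[C@](C)(O)CC2(C[C@@H](C)C=C)SCCCS2)(C(C)C)O1 | intermediate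
37 | (1R)-1-[(2S,5S)-5-[(1E,3R)-3-hydroxy-3-methyl-4-{2-[(2R)-2-methylbut-3-en-1-yl]-1,3-dithian-2-yl}but-1-en-1-yl]-2-methyl-5-(propan-2-yl)oxolan-2-yl]prop-2-en-1-ol | C=C[C@@H](O)[C@]1(C)CC[C@@](/C=C/[C@](C)(O)CC2(C[C@@H](C)C=C)SCCCS2)(C(C)C)O1 | intermediate
38 | C1 acetate of 37 | C=C[C@@H](OC(C)=O)[C@]1(C)CC[C@@](/C=C/[C@](C)(O)CC2(C[C@@H](C)C=C)SCCCS2)(C(C)C)O1 | intermediate
39 | (1R)-1-[(2S,5S)-5-[(1E,3R,7R)-3-hydroxy-3,7-dimethyl-5-oxonona-1,8-dien-1-yl]-2-methyl-5-(propan-2-yl)oxolan-2-yl]prop-2-en-1-yl acetate | C=C[C@@H](OC(C)=O)[C@]1(C)CC[C@@](/C=C/[C@](C)(O)CC(=O)C[C@@H](C)C=C)(C(C)C)O1 | intermediate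
40 | macrocyclic diene: the target with an additional C2=C3 double bond (1R,4R,8R,9E,11S,14S; C2=C3 drawn E, either geometry serves) | CC(=O)O[C@@H]1/C=C/[C@H](C)CC(=O)C[C@@](C)(O)/C=C/[C@@]2(C(C)C)CC[C@]1(C)O2 | intermediate
41 | target CNP0131678.1: (1R,4S,8R,9E,11S,14S)-8-hydroxy-4,8,14-trimethyl-6-oxo-11-(propan-2-yl)-11,14-epoxycyclotetradec-9-en-1-yl acetate (numbering of the plan) | CC(=O)O[C@@H]1CC[C@H](C)CC(=O)C[C@@](C)(O)/C=C/[C@@]2(C(C)C)CC[C@]1(C)O2 | target

**Step count and risks**

Total: 26 steps. Longest linear sequence: 20 steps (steps 1–13, 15, 21–26); side branches are step 14 (one step) and steps 16–20 (five steps).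

Steps most likely to fail:

1. Step 7. The first (3+2) addition may discriminate the two enoyl faces only partly (the (Z)-β,β-disubstituted enoyl is a more crowded case for the sultam), and the manganate esters may over-oxidise. Fallback, setting out from 10 and coming back at 19: facial control is moved from the sultam imide to the ester of a trityl-shielded cyclohexanol, an auxiliary class that is also known in permanganate oxidative cyclisations of dienoates. Acid 10 is esterified (DCC, DMAP) with trans-2-tritylcyclohexan-1-ol (as the single enantiomer that exposes the Cα-si face) to give the dienoate F1. KMnO4/AcOH gives the cis-THF diol ester F2, freed of its diastereomer by chromatography. Mitsunobu thioetherification gives the sulfide F3, silylation (TBSOTf, 2,6-lutidine) gives the silyl ether F4, and DIBAL reduction releases the auxiliary and delivers alcohol 19.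

2. Step 15. The α-sulfonyl carbanion 25 may expel the ring oxygen (β-elimination that opens the THF) or, being neopentyl, may add too slowly to the aldehyde. Fallback, setting out from 16 and coming back at 26: the polarity is reversed so that C10 is the aldehyde.
 - Bis-silylation of 16 (TBSOTf) gives the bis-silyl ether imide F5, and LiBH4 gives the C2 alcohol F6.
 - Dess–Martin oxidation gives the aldehyde F7 and Wittig methylenation the vinyl compound F8.
 - HF·pyridine removes the more accessible primary silyl ether to give the C10 alcohol F9, and Swern oxidation gives the non-enolisable C10 aldehyde F10.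
 - Wittig reaction with 1-(triphenylphosphoranylidene)propan-2-one gives the (E)-enone F11.
 - Corey–Chaykovsky epoxidation of the ketone with dimethylsulfonium methylide gives the vinyl epoxide 26 together with its C8 epimer F12, which is removed by chromatography. C8 is then no longer drawn from the chiral pool.

3. Step 21. The hindered dithiane anion may attack C10 (SN2′) or deprotonate the epoxide methyl group instead of opening the ring at C7. Fallback, setting out from 34, 23 and 22 and coming back at 37: the order of the two unions is reversed, so that the epoxide opening is done on a saturated glycidyl ether.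
 - (S)-2-Methylglycidol 23 is silylated (TESCl, imidazole) to the glycidyl triethylsilyl ether F13.
 - Lithiated dithiane 35 opens it at CH2 to give the tertiary alcohol F14, and TBSOTf gives the bis-silyl ether F15.
 - PPTS in MeOH frees the primary alcohol F16, and Swern oxidation gives the α-silyloxy aldehyde F17.
 - Julia–Kocienski olefination with the carbanion 25 of sulfone 22 gives the (E)-alkene F18.
 - TBAF removes both silyl ethers and rejoins the route at diol 37.

**Further compounds**

F1 | step 7 | trans-2-tritylcyclohexyl (2Z)-3,7-dimethyl-6-methylideneoct-2-enoate (hand of the auxiliary not drawn in F1–F4) | O=C(/C=C(C)\CCC(=C)C(C)C)OC1CCCCC1C(c1ccccc1)(c1ccccc1)c1ccccc1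
F2 | step 7 | trans-2-tritylcyclohexyl (2S)-2-hydroxy-2-[(2S,5S)-5-(hydroxymethyl)-2-methyl-5-(propan-2-yl)oxolan-2-yl]acetate | O=C([C@@H](O)[C@]1(C)CC[C@@](CO)(C(C)C)O1)OC1CCCCC1C(c1ccccc1)(c1ccccc1)c1ccccc1
F3 | step 7 | C10 (1-phenyl-1H-tetrazol-5-yl) sulfide of F2 | O=C([C@@H](O)[C@]1(C)CC[C@@](CSc2nnnn2-c2ccccc2)(C(C)C)O1)OC1CCCCC1C(c1ccccc1)(c1ccccc1)c1ccccc1
F4 | step 7 | C1 tert-butyldimethylsilyl ether of F3 | O=C([C@@H](O[Si](C)(C)C(C)(C)C)[C@]1(C)CC[C@@](CSc2nnnn2-c2ccccc2)(C(C)C)O1)OC1CCCCC1C(c1ccccc1)(c1ccccc1)c1ccccc1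
F5 | step 15 | bis(tert-butyldimethylsilyl) ether of 16 (C1–O and C10–O) | CC1(C)[C@H]2CC[C@@]13CS(=O)(=O)N([C@H]3C2)C(=O)[C@@H](O[Si](C)(C)C(C)(C)C)[C@]4(C)CC[C@@](CO[Si](C)(C)C(C)(C)C)(C(C)C)O4
F6 | step 15 | (2R)-2-[(tert-butyldimethylsilyl)oxy]-2-[(2S,5S)-5-{[(tert-butyldimethylsilyl)oxy]methyl}-2-methyl-5-(propan-2-yl)oxolan-2-yl]ethan-1-ol | OC[C@@H](O[Si](C)(C)C(C)(C)C)[C@]1(C)CC[C@@](CO[Si](C)(C)C(C)(C)C)(C(C)C)O1
F7 | step 15 | (2S)-2-[(tert-butyldimethylsilyl)oxy]-2-[(2S,5S)-5-{[(tert-butyldimethylsilyl)oxy]methyl}-2-methyl-5-(propan-2-yl)oxolan-2-yl]acetaldehyde | O=C[C@@H](O[Si](C)(C)C(C)(C)C)[C@]1(C)CC[C@@](CO[Si](C)(C)C(C)(C)C)(C(C)C)O1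
F8 | step 15 | C2-vinyl bis-silyl ether (C1 R; C11 and C14 S) | C=C[C@@H](O[Si](C)(C)C(C)(C)C)[C@]1(C)CC[C@@](CO[Si](C)(C)C(C)(C)C)(C(C)C)O1
F9 | step 15 | {(2S,5S)-5-[(1R)-1-[(tert-butyldimethylsilyl)oxy]prop-2-en-1-yl]-5-methyl-2-(propan-2-yl)oxolan-2-yl}methanol | C=C[C@@H](O[Si](C)(C)C(C)(C)C)[C@]1(C)CC[C@@](CO)(C(C)C)O1
F10 | step 15 | (2S,5S)-5-[(1R)-1-[(tert-butyldimethylsilyl)oxy]prop-2-en-1-yl]-5-methyl-2-(propan-2-yl)oxolane-2-carbaldehyde | C=C[C@@H](O[Si](C)(C)C(C)(C)C)[C@]1(C)CC[C@@](C=O)(C(C)C)O1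
F11 | step 15 | (3E)-4-{(2S,5S)-5-[(1R)-1-[(tert-butyldimethylsilyl)oxy]prop-2-en-1-yl]-5-methyl-2-(propan-2-yl)oxolan-2-yl}but-3-en-2-one | C=C[C@@H](O[Si](C)(C)C(C)(C)C)[C@]1(C)CC[C@@](/C=C/C(C)=O)(C(C)C)O1
F12 | step 15 | C8 epimer of 26 [(2R)-2-methyloxiran-2-yl] | C=C[C@@H](O[Si](C)(C)C(C)(C)C)[C@]1(C)CC[C@@](/C=C/[C@]2(C)CO2)(C(C)C)O1
F13 | step 21 | triethyl{[(2R)-2-methyloxiran-2-yl]methoxy}silane | CC[Si](CC)(CC)OC[C@@]1(C)CO1
F14 | step 21 | (2R)-2-methyl-1-{2-[(2R)-2-methylbut-3-en-1-yl]-1,3-dithian-2-yl}-3-[(triethylsilyl)oxy]propan-2-ol | CC[Si](CC)(CC)OC[C@](C)(O)CC1(C[C@@H](C)C=C)SCCCS1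
F15 | step 21 | tertiary tert-butyldimethylsilyl ether of F14 | CC[Si](CC)(CC)OC[C@](C)(O[Si](C)(C)C(C)(C)C)CC1(C[C@@H](C)C=C)SCCCS1
F16 | step 21 | (2R)-2-[(tert-butyldimethylsilyl)oxy]-2-methyl-3-{2-[(2R)-2-methylbut-3-en-1-yl]-1,3-dithian-2-yl}propan-1-ol | OC[C@](C)(O[Si](C)(C)C(C)(C)C)CC1(C[C@@H](C)C=C)SCCCS1
F17 | step 21 | (2R)-2-[(tert-butyldimethylsilyl)oxy]-2-methyl-3-{2-[(2R)-2-methylbut-3-en-1-yl]-1,3-dithian-2-yl}propanal | O=C[C@](C)(O[Si](C)(C)C(C)(C)C)CC1(C[C@@H](C)C=C)SCCCS1
F18 | step 21 | C8 tert-butyldimethylsilyl ether of 36 | C=C[C@@H](O[Si](C)(C)C(C)(C)C)[C@]1(C)CC[C@@](/C=C/[C@](C)(O[Si](C)(C)C(C)(C)C)CC2(C[C@@H](C)C=C)SCCCS2)(C(C)C)O1
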